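**Retrosynthetic overview** (azulene numbering for the hydroazulenes: C1 carries the angelate, C3 the carbinol and isopropyl, C4 the benzoate, C6 the ring methyl, C8a the angular methyl)

1. The two esters are removed last (C1 angelate, C4 trimethoxybenzoate); the C4 carbinol comes from a C4 ketone by hydride delivered from the C3 tertiary hydroxyl.
2. Key disconnection: bonds C4–C5 and C6–C7 of the seven-membered ring. C5–C6 with the C6 methyl is excised as a but-2-ynoate, leaving a cis-bicyclo[3.3.0]octan-2-one. The enabling feature is that the C4 oxygen sits one CH2 (C5) away from the C6=C7 alkene, which is the pattern left by inserting an alkyne between carbonyl carbon and α-carbon of a cyclopentanone, and that the C3a–C8a fusion is cis, the only fusion a bicyclo[3.3.0]octane allows.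
3. The C3 carbinol comes from isopropyl addition to the convex face of a C3 ketone; the second five-membered ring from gold-catalysed 5-exo-dig closure of a silyl enol ether onto a butynyl chain.
4. The quaternary C8a comes from cuprate methylation anti to the silyloxy group of (S)-4-silyloxycyclopentenone, the single source of chirality.
5. Ring order: cyclopentane ring A (from the starting enone), then a second cyclopentane, then its enlargement to the cycloheptene ring B.

Key step: step 10

Remark: β-keto ester 19 is written as its hydrogen-bonded enol tautomer; allyl but-2-ynoate is made in step 9 because its commercial availability is not assumed.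

Step 1
Reactants: 1 (S)-4-[(tert-butyldimethylsilyl)oxy]cyclopent-2-en-1-one; 2 (4-bromobut-1-yn-1-yl)trimethylsilane
Product: 4 (3S,4S)-4-[(tert-butyldimethylsilyl)oxy]-1-[(trimethylsilyl)oxy]-3-[4-(trimethylsilyl)but-3-yn-1-yl]cyclopent-1-ene, via Grignard reagent 3 (not isolated)
Conditions: 2, Mg, THF, 40 °C; then CuBr·SMe2 (10 mol%), Me3SiCl, 1, THF, −78 °C; Et3N, cold aq. NaHCO3
Reagents that add atoms: chlorotrimethylsilane, C[Si](C)(C)Cl
Why: Copper-catalysed conjugate addition of a Grignard reagent with in situ silylation is the standard 1,4-addition to 4-silyloxycyclopentenones; the chain enters anti to the silyloxy group (a centre erased in step 2), and trapping as the silyl enol ether prevents enolate equilibration and β-elimination of the silyloxy group.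

Step 2
Reactants: 4 (3S,4S)-4-[(tert-butyldimethylsilyl)oxy]-1-[(trimethylsilyl)oxy]-3-[4-(trimethylsilyl)but-3-yn-1-yl]cyclopent-1-ene
Product: 5 (S)-4-[(tert-butyldimethylsilyl)oxy]-3-[4-(trimethylsilyl)but-3-yn-1-yl]cyclopent-2-en-1-one
Conditions: Pd(OAc)2 (1.05 equiv), MeCN, rt
Reagents that add atoms: none
Why: Saegusa–Ito oxidation (palladation of the silyl enol ether, then β-hydride elimination toward the chain-bearing carbon) should regenerate the enone, now β-substituted, without touching the silyloxy stereocentre.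

Step 3
Reactants: 5 (S)-4-[(tert-butyldimethylsilyl)oxy]-3-[4-(trimethylsilyl)but-3-yn-1-yl]cyclopent-2-en-1-one
Product: 7 (3R,4S)-4-[(tert-butyldimethylsilyl)oxy]-3-methyl-1-{[tri(propan-2-yl)silyl]oxy}-3-[4-(trimethylsilyl)but-3-yn-1-yl]cyclopent-1-ene, via lithium enolate 6 (not isolated)
Conditions: Me2CuLi (from CuI, 2 MeLi), Et2O, −78 → −20 °C; then iPr3SiOTf, −78 → 0 °C
Reagents that add atoms: lithium dimethylcuprate, [Li+].C[Cu-]C; triisopropylsilyl trifluoromethanesulfonate, CC(C)[Si](C(C)C)(C(C)C)OS(=O)(=O)C(F)(F)F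
Why: Gilman cuprate 1,4-addition to the β,β-disubstituted enone should set the quaternary carbon with methyl anti to the adjacent silyloxy group (chain cis to it), and O-silylation of the regiodefined enolate fixes the enol ether on the side needed for ring closure.

Step 4
Reactants: 7 (3R,4S)-4-[(tert-butyldimethylsilyl)oxy]-3-methyl-1-{[tri(propan-2-yl)silyl]oxy}-3-[4-(trimethylsilyl)but-3-yn-1-yl]cyclopent-1-ene
Product: 8 (3R,4S)-3-(but-3-yn-1-yl)-4-[(tert-butyldimethylsilyl)oxy]-3-methyl-1-{[tri(propan-2-yl)silyl]oxy}cyclopent-1-ene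
Conditions: K2CO3 (0.3 equiv), MeOH–THF, rt
Reagents that add atoms: none
Why: Base-catalysed methanolysis is selective for the alkynyl C–Si bond; the bulky silyl enol ether and the secondary silyl ether should survive, and the ketone stays masked so that no base-sensitive β-silyloxy ketone is exposed.

Step 5
Reactants: 8 (3R,4S)-3-(but-3-yn-1-yl)-4-[(tert-butyldimethylsilyl)oxy]-3-methyl-1-{[tri(propan-2-yl)silyl]oxy}cyclopent-1-ene
Product: 9 (3S,3aR,6aS)-3-[(tert-butyldimethylsilyl)oxy]-3a-methyl-6-methylidene-3,3a,4,5,6,6a-hexahydropentalen-1(2H)-one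
Conditions: AuCl(PPh3) (10 mol%), AgBF4 (10 mol%), CH2Cl2–MeOH (10:1), rt
Reagents that add atoms: none
Why: Gold-catalysed Conia-ene-type carbocyclisation of a silyl enol ether onto a terminal alkyne (5-exo-dig, then protodeauration and silyl transfer to methanol); the tether on the quaternary carbon can reach the adjacent enol carbon only from its own face, so the bicyclo[3.3.0]octanone is cis-fused with the ring-fusion hydrogen cis to the angular methyl.

Step 6
Reactants: 9 (3S,3aR,6aS)-3-[(tert-butyldimethylsilyl)oxy]-3a-methyl-6-methylidene-3,3a,4,5,6,6a-hexahydropentalen-1(2H)-one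
Product: 10 (1S,3S,3aR,6aS)-3-[(tert-butyldimethylsilyl)oxy]-3a-methyl-6-methylidene-1-(propan-2-yl)octahydropentalen-1-ol
Conditions: iPrMgCl, CeCl3, THF, −78 → 0 °C
Reagents that add atoms: isopropylmagnesium chloride, CC(C)[Mg]Cl
Why: Organocerium 1,2-addition suppresses enolisation of the β,γ-unsaturated ketone and β-hydride reduction; attack on the convex face of the cis-diquinane (the concave face is blocked by the other ring and the silyloxy group) should put isopropyl cis to the ring-fusion hydrogen and the new hydroxyl on the concave face.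

Step 7
Reactants: 10 (1S,3S,3aR,6aS)-3-[(tert-butyldimethylsilyl)oxy]-3a-methyl-6-methylidene-1-(propan-2-yl)octahydropentalen-1-ol
Product: 11 (1S,3S,3aR,6aS)-3-[(tert-butyldimethylsilyl)oxy]-3a-methyl-6-methylidene-1-(propan-2-yl)-1-[(trimethylsilyl)oxy]octahydropentalene
Conditions: Me3SiOTf, 2,6-lutidine, CH2Cl2, −78 → 0 °C
Reagents that add atoms: trimethylsilyl trifluoromethanesulfonate, C[Si](C)(C)OS(=O)(=O)C(F)(F)F
Why: Silyl triflate silylation of a hindered tertiary alcohol; the temporary ether guards the coming β-hydroxy ketone against retro-aldol cleavage and dehydration during enamine formation and is lost in the acidic work-up of step 10.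

Step 8
Reactants: 11 (1S,3S,3aR,6aS)-3-[(tert-butyldimethylsilyl)oxy]-3a-methyl-6-methylidene-1-(propan-2-yl)-1-[(trimethylsilyl)oxy]octahydropentalene
Product: 12 (3aR,4S,6S,6aS)-4-[(tert-butyldimethylsilyl)oxy]-3a-methyl-6-(propan-2-yl)-6-[(trimethylsilyl)oxy]-3,3a,4,5,6,6a-hexahydropentalen-1(2H)-one
Conditions: O3, CH2Cl2, −78 °C; then PPh3, −78 °C → rt
Reagents that add atoms: ozone, [O-][O+]=O
Why: Ozonolysis with reductive work-up cleaves the only alkene to the cyclopentanone; the silyl ethers are inert.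

Step 9
Reactants: 13 but-2-ynoic acid; 14 prop-2-en-1-ol
Product: 15 prop-2-en-1-yl but-2-ynoate
Conditions: DCC, DMAP (5 mol%), CH2Cl2, 0 °C → rt
Reagents that add atoms: none
Why: Steglich esterification; the allyl ester is chosen so that the ester carried into the ring in step 10 can be removed under near-neutral conditions in step 11.

Step 10
Reactants: 12 (3aR,4S,6S,6aS)-4-[(tert-butyldimethylsilyl)oxy]-3a-methyl-6-(propan-2-yl)-6-[(trimethylsilyl)oxy]-3,3a,4,5,6,6a-hexahydropentalen-1(2H)-one; 15 prop-2-en-1-yl but-2-ynoate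
Product: 19 prop-2-en-1-yl (1S,3S,3aS,8aR)-1-[(tert-butyldimethylsilyl)oxy]-3,4-dihydroxy-6,8a-dimethyl-3-(propan-2-yl)-1,2,3,3a,8,8a-hexahydroazulene-5-carboxylate (enol form), via pyrrolidine enamine 16 (not isolated), via aminocyclobutene cycloadduct 17 (not isolated), via ring-opened aminodiene ester 18 (not isolated)
Conditions: pyrrolidine (3 equiv), TsOH (2 mol%), PhH, reflux (Dean–Stark), then evaporate; 15 (1.3 equiv), PhMe, 25 → 100 °C; then 1 M aq. HCl–THF, rt
Reagents that add atoms: water, O
Why: Condensation at the cyclopentanone carbonyl (pentalenone C1) gives the less substituted enamine 16, toward the C2 methylene, because the alternative toward the ring-fusion carbon C6a is tertiary and flanked by the fully substituted C6; its β-carbon adds to the methyl-bearing β-carbon of ynoate 15, and the iminium/allenoate zwitterion collapses by 4-exo-trig closure onto the iminium carbon to the aminocyclobutene 17 (formal [2+2] cycloaddition), which makes the azulene C6–C7 and C4–C5 bonds in one sequence. Opening of 17 across the old C1–C2 bond (push from nitrogen, pull from the ester) enlarges the five-membered ring to the seven-membered ring of 18; the closest known reaction type is the enamine–acetylenic ester two-carbon ring enlargement of cyclic ketones. The only ring closed is the transient cyclobutene, so the cycloheptadiene arises by ring enlargement and not by a medium-ring closure. No lasting stereocentre is created (both cyclobutene fusion carbons become sp2), and C3a/C8a keep the cis fusion fixed in the bicyclo[3.3.0]octane because C3a never becomes part of the enamine. The selectivities needed are the enamine regiochemistry (secured by substitution as above) and the orientation of the ynoate (secured by its polarisation), which together place the methyl on C6, the alkene at C6=C7 and the removable ester on C5. Mild acid then hydrolyses the vinylogous carbamate and the tertiary trimethylsilyl ether to give 19.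

Step 11
Reactants: 19 prop-2-en-1-yl (1S,3S,3aS,8aR)-1-[(tert-butyldimethylsilyl)oxy]-3,4-dihydroxy-6,8a-dimethyl-3-(propan-2-yl)-1,2,3,3a,8,8a-hexahydroazulene-5-carboxylate
Product: 20 (1S,3S,3aS,8aR)-1-[(tert-butyldimethylsilyl)oxy]-3-hydroxy-6,8a-dimethyl-3-(propan-2-yl)-2,3,3a,5,8,8a-hexahydroazulen-4(1H)-one
Conditions: Pd(OAc)2 (5 mol%), PPh3 (20 mol%), HCO2H, Et3N, THF, rt
Reagents that add atoms: none
Why: Tsuji–Trost-type deallylation of the allyl β-keto ester by zerovalent palladium formed in situ, with formate as hydride source, then decarboxylation of the β-keto acid; kinetic protonation at C5 under these near-neutral conditions should keep the C6=C7 alkene out of conjugation and leave the C3a centre untouched.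

Step 12
Reactants: 20 (1S,3S,3aS,8aR)-1-[(tert-butyldimethylsilyl)oxy]-3-hydroxy-6,8a-dimethyl-3-(propan-2-yl)-2,3,3a,5,8,8a-hexahydroazulen-4(1H)-one
Product: 21 (1S,3S,3aR,4R,8aR)-1-[(tert-butyldimethylsilyl)oxy]-6,8a-dimethyl-3-(propan-2-yl)-1,2,3,3a,4,5,8,8a-octahydroazulene-3,4-diol
Conditions: Me4NBH(OAc)3, MeCN–AcOH (1:1), −30 → −20 °C
Reagents that add atoms: none
Why: Hydroxyl-directed (Evans–Saksena) reduction: the C3 tertiary hydroxyl on the concave face exchanges onto boron and delivers hydride to the concave face of the C4 carbonyl, so the new hydroxyl should end on the convex face (cis to the ring-fusion hydrogen and the angular methyl), the opposite of what an external hydride would give.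

Step 13
Reactants: 21 (1S,3S,3aR,4R,8aR)-1-[(tert-butyldimethylsilyl)oxy]-6,8a-dimethyl-3-(propan-2-yl)-1,2,3,3a,4,5,8,8a-octahydroazulene-3,4-diol; 22 3,4,5-trimethoxybenzoyl chloride
Product: 23 (1S,3S,3aR,4R,8aR)-1-[(tert-butyldimethylsilyl)oxy]-3-hydroxy-6,8a-dimethyl-3-(propan-2-yl)-1,2,3,3a,4,5,8,8a-octahydroazulen-4-yl 3,4,5-trimethoxybenzoate
Conditions: Et3N, DMAP (10 mol%), CH2Cl2, 0 °C → rt
Reagents that add atoms: none
Why: DMAP-catalysed acylation; only the secondary C4 hydroxyl should react, the tertiary C3 hydroxyl being inert and C1 still silylated.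

Step 14
Reactants: 23 (1S,3S,3aR,4R,8aR)-1-[(tert-butyldimethylsilyl)oxy]-3-hydroxy-6,8a-dimethyl-3-(propan-2-yl)-1,2,3,3a,4,5,8,8a-octahydroazulen-4-yl 3,4,5-trimethoxybenzoate
Product: 24 (1S,3S,3aR,4R,8aR)-1,3-dihydroxy-6,8a-dimethyl-3-(propan-2-yl)-1,2,3,3a,4,5,8,8a-octahydroazulen-4-yl 3,4,5-trimethoxybenzoate
Conditions: HF·pyridine, THF–pyridine, 0 °C → rt
Reagents that add atoms: none
Why: Fluoride cleavage of the secondary silyl ether under buffered conditions that should leave the aryl ester, the tertiary alcohol and the alkene untouched.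

Step 15
Reactants: 24 (1S,3S,3aR,4R,8aR)-1,3-dihydroxy-6,8a-dimethyl-3-(propan-2-yl)-1,2,3,3a,4,5,8,8a-octahydroazulen-4-yl 3,4,5-trimethoxybenzoate; 25 (2Z)-2-methylbut-2-enoic acid (angelic acid)
Product: 27 (1S,3S,3aR,4R,8aR)-3-hydroxy-6,8a-dimethyl-1-{[(2Z)-2-methylbut-2-enoyl]oxy}-3-(propan-2-yl)-1,2,3,3a,4,5,8,8a-octahydroazulen-4-yl 3,4,5-trimethoxybenzoate, via mixed anhydride 26 (not isolated)
Conditions: 2,4,6-trichlorobenzoyl chloride, Et3N, PhMe, rt; then 24, 75 °C
Reagents that add atoms: none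
Why: Yamaguchi-type mixed-anhydride esterification run without a nucleophilic catalyst is the usual way to acylate hindered alcohols with angelic acid without Z to E isomerisation; the tertiary C3 hydroxyl should not compete.

**Compound list**

1 | (S)-4-[(tert-butyldimethylsilyl)oxy]cyclopent-2-en-1-one | CC(C)(C)[Si](C)(C)O[C@@H]1C=CC(=O)C1 | starting material
2 | (4-bromobut-1-yn-1-yl)trimethylsilane | C[Si](C)(C)C#CCCBr | starting material
3 | [4-(trimethylsilyl)but-3-yn-1-yl]magnesium bromide | C[Si](C)(C)C#CCC[Mg]Br | intermediate (not isolated)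
4 | (3S,4S)-4-[(tert-butyldimethylsilyl)oxy]-1-[(trimethylsilyl)oxy]-3-[4-(trimethylsilyl)but-3-yn-1-yl]cyclopent-1-ene (3,4-trans) | CC(C)(C)[Si](C)(C)O[C@@H]1[C@@H](CCC#C[Si](C)(C)C)C=C(O[Si](C)(C)C)C1 | intermediate
5 | (S)-4-[(tert-butyldimethylsilyl)oxy]-3-[4-(trimethylsilyl)but-3-yn-1-yl]cyclopent-2-en-1-one | CC(C)(C)[Si](C)(C)O[C@@H]1C(CCC#C[Si](C)(C)C)=CC(=O)C1 | intermediate
6 | lithium (3R,4S)-4-[(tert-butyldimethylsilyl)oxy]-3-methyl-3-[4-(trimethylsilyl)but-3-yn-1-yl]cyclopent-1-en-1-olate | CC(C)(C)[Si](C)(C)O[C@@H]1[C@](C)(CCC#C[Si](C)(C)C)C=C(O[Li])C1 | intermediate (not isolated)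
7 | (3R,4S)-4-[(tert-butyldimethylsilyl)oxy]-3-methyl-1-{[tri(propan-2-yl)silyl]oxy}-3-[4-(trimethylsilyl)but-3-yn-1-yl]cyclopent-1-ene (methyl trans to the silyloxy group) | CC(C)(C)[Si](C)(C)O[C@@H]1[C@](C)(CCC#C[Si](C)(C)C)C=C(O[Si](C(C)C)(C(C)C)C(C)C)C1 | intermediate
8 | (3R,4S)-3-(but-3-yn-1-yl)-4-[(tert-butyldimethylsilyl)oxy]-3-methyl-1-{[tri(propan-2-yl)silyl]oxy}cyclopent-1-ene | CC(C)(C)[Si](C)(C)O[C@@H]1[C@](C)(CCC#C)C=C(O[Si](C(C)C)(C(C)C)C(C)C)C1 | intermediate
9 | (3S,3aR,6aS)-3-[(tert-butyldimethylsilyl)oxy]-3a-methyl-6-methylidene-3,3a,4,5,6,6a-hexahydropentalen-1(2H)-one (cis-fused) | CC(C)(C)[Si](C)(C)O[C@H]1CC(=O)[C@H]2C(=C)CC[C@@]12C | intermediate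
10 | (1S,3S,3aR,6aS)-3-[(tert-butyldimethylsilyl)oxy]-3a-methyl-6-methylidene-1-(propan-2-yl)octahydropentalen-1-ol | CC(C)(C)[Si](C)(C)O[C@H]1C[C@](O)(C(C)C)[C@H]2C(=C)CC[C@@]12C | intermediate
11 | (1S,3S,3aR,6aS)-3-[(tert-butyldimethylsilyl)oxy]-3a-methyl-6-methylidene-1-(propan-2-yl)-1-[(trimethylsilyl)oxy]octahydropentalene | CC(C)(C)[Si](C)(C)O[C@H]1C[C@](O[Si](C)(C)C)(C(C)C)[C@H]2C(=C)CC[C@@]12C | intermediate
12 | (3aR,4S,6S,6aS)-4-[(tert-butyldimethylsilyl)oxy]-3a-methyl-6-(propan-2-yl)-6-[(trimethylsilyl)oxy]-3,3a,4,5,6,6a-hexahydropentalen-1(2H)-one | CC(C)(C)[Si](C)(C)O[C@H]1C[C@](O[Si](C)(C)C)(C(C)C)[C@H]2C(=O)CC[C@@]12C | intermediate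
13 | but-2-ynoic acid | CC#CC(=O)O | starting material
14 | prop-2-en-1-ol | C=CCO | starting material
15 | prop-2-en-1-yl but-2-ynoate | CC#CC(=O)OCC=C | intermediate
16 | pyrrolidine enamine of 12 (C1=C2 enamine of the pentalenone; stereocentres as in 12) | CC(C)(C)[Si](C)(C)O[C@H]1C[C@](O[Si](C)(C)C)(C(C)C)[C@H]2C(N3CCCC3)=CC[C@@]12C | intermediate (not isolated)
17 | aminocyclobutene cycloadduct: allyl cyclobutenecarboxylate cis-fused on the convex face across the former C1–C2 bond of 16, pyrrolidinyl on the former carbonyl carbon, methyl on the cyclobutene carbon next to the former C2 | CC(C)(C)[Si](C)(C)O[C@H]1C[C@](O[Si](C)(C)C)(C(C)C)[C@H]2[C@]3(N4CCCC4)C(C(=O)OCC=C)=C(C)[C@@H]3C[C@@]12C | intermediate (not isolated)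
18 | ring-opened aminodiene ester: prop-2-en-1-yl 1-[(tert-butyldimethylsilyl)oxy]-6,8a-dimethyl-3-(propan-2-yl)-4-(pyrrolidin-1-yl)-3-[(trimethylsilyl)oxy]-1,2,3,3a,8,8a-hexahydroazulene-5-carboxylate (stereocentres as in 12) | CC(C)(C)[Si](C)(C)O[C@H]1C[C@](O[Si](C)(C)C)(C(C)C)[C@H]2C(N3CCCC3)=C(C(=O)OCC=C)C(C)=CC[C@@]12C | intermediate (not isolated)
19 | prop-2-en-1-yl (1S,3S,3aS,8aR)-1-[(tert-butyldimethylsilyl)oxy]-3,4-dihydroxy-6,8a-dimethyl-3-(propan-2-yl)-1,2,3,3a,8,8a-hexahydroazulene-5-carboxylate (enol form of the 4-oxo ester) | CC(C)(C)[Si](C)(C)O[C@H]1C[C@](O)(C(C)C)[C@H]2C(O)=C(C(=O)OCC=C)C(C)=CC[C@@]12C | intermediate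
20 | (1S,3S,3aS,8aR)-1-[(tert-butyldimethylsilyl)oxy]-3-hydroxy-6,8a-dimethyl-3-(propan-2-yl)-2,3,3a,5,8,8a-hexahydroazulen-4(1H)-one | CC(C)(C)[Si](C)(C)O[C@H]1C[C@](O)(C(C)C)[C@H]2C(=O)CC(C)=CC[C@@]12C | intermediate
21 | (1S,3S,3aR,4R,8aR)-1-[(tert-butyldimethylsilyl)oxy]-6,8a-dimethyl-3-(propan-2-yl)-1,2,3,3a,4,5,8,8a-octahydroazulene-3,4-diol | CC(C)(C)[Si](C)(C)O[C@H]1C[C@](O)(C(C)C)[C@H]2[C@H](O)CC(C)=CC[C@@]12C | intermediate
22 | 3,4,5-trimethoxybenzoyl chloride | COc1cc(cc(OC)c1OC)C(Cl)=O | starting material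
23 | (1S,3S,3aR,4R,8aR)-1-[(tert-butyldimethylsilyl)oxy]-3-hydroxy-6,8a-dimethyl-3-(propan-2-yl)-1,2,3,3a,4,5,8,8a-octahydroazulen-4-yl 3,4,5-trimethoxybenzoate | CC(C)(C)[Si](C)(C)O[C@H]1C[C@](O)(C(C)C)[C@H]2[C@H](OC(=O)c3cc(OC)c(OC)c(OC)c3)CC(C)=CC[C@@]12C | intermediate
24 | (1S,3S,3aR,4R,8aR)-1,3-dihydroxy-6,8a-dimethyl-3-(propan-2-yl)-1,2,3,3a,4,5,8,8a-octahydroazulen-4-yl 3,4,5-trimethoxybenzoate | O[C@H]1C[C@](O)(C(C)C)[C@H]2[C@H](OC(=O)c3cc(OC)c(OC)c(OC)c3)CC(C)=CC[C@@]12C | intermediate
25 | (2Z)-2-methylbut-2-enoic acid (angelic acid) | C/C=C(/C)C(=O)O | starting material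
26 | (2Z)-2-methylbut-2-enoic 2,4,6-trichlorobenzoic anhydride | C/C=C(/C)C(=O)OC(=O)c1c(Cl)cc(Cl)cc1Cl | intermediate (not isolated)
27 | (1S,3S,3aR,4R,8aR)-3-hydroxy-6,8a-dimethyl-1-{[(2Z)-2-methylbut-2-enoyl]oxy}-3-(propan-2-yl)-1,2,3,3a,4,5,8,8a-octahydroazulen-4-yl 3,4,5-trimethoxybenzoate | C/C=C(/C)C(=O)O[C@H]1C[C@](O)(C(C)C)[C@H]2[C@H](OC(=O)c3cc(OC)c(OC)c(OC)c3)CC(C)=CC[C@@]12C | target

**Count and risks**

Total step count: 15. Longest linear sequence: 14 (steps 1–8 and 10–15, from 1).

Steps most likely to fail: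

Step 10. The β-methyl ynoate may be too weak an electrophile for the enamine, or the zwitterion may be diverted by proton transfer to an open-chain Michael adduct before the cyclobutene closes. The fallback makes the same two bonds from the silyl enol ether under Lewis acid activation. It sets out from 12: LiN(iPr)2 and Me3SiCl (THF, −78 °C) should deprotonate the CH2 and not the ring-fusion CH and give the kinetic trimethylsilyl enol ether of 12 F1. An EtAlCl2-promoted [2+2] cycloaddition with 15 (CH2Cl2, −78 → −20 °C) should give the siloxycyclobutene cycloadduct F2. Bu4NF buffered with AcOH (THF, 0 °C) would then free the cyclobutanolate, which opens by retro-aldol cleavage of the ring-fusion bond and loses the tertiary silyl ether in the same operation. The fallback comes back to the route at 19.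

Step 12. Ligand exchange of the hindered tertiary hydroxyl onto boron may be too slow, so that hydride arrives from outside on the convex face and facial selectivity is lost or reversed. The fallback accepts convex-face attack and corrects it by inversion. It sets out from 20: LiBH(sBu)3 (THF, −78 °C) should give the C4-epimeric diol F3 by attack on the convex face. Mitsunobu esterification of F3 with 3,4,5-trimethoxybenzoic acid (PPh3, diisopropyl azodicarboxylate, PhMe, 0 °C → rt) would invert C4 and install the benzoate in one step. The fallback comes back to the route at 23.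

Step 15. Acylation of the hindered C1 hydroxyl (next to the quaternary carbon, on the concave face) may need forcing that isomerises the angeloyl group to the E (tigloyl) form. The fallback builds the Z alkene on the molecule instead. It sets out from 24: DCC/DMAP coupling with 2-[bis(2,2,2-trifluoroethoxy)phosphoryl]propanoic acid should give the phosphonopropionate ester F4. Still–Gennari olefination of F4 with acetaldehyde (KN(SiMe3)2, 18-crown-6, THF, −78 °C) should form the Z-trisubstituted enoate. The fallback comes back to the route at 27.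

Further compounds
F1 | step 10 | trimethylsilyl enol ether of 12 (C1=C2 of the pentalenone, O-silylated; stereocentres as in 12) | CC(C)(C)[Si](C)(C)O[C@H]1C[C@](O[Si](C)(C)C)(C(C)C)[C@H]2C(O[Si](C)(C)C)=CC[C@@]12C
F2 | step 10 | siloxycyclobutene cycloadduct (allyl cyclobutenecarboxylate cis-fused on the convex face across the former C1–C2 bond, trimethylsilyloxy on the former carbonyl carbon) | CC(C)(C)[Si](C)(C)O[C@H]1C[C@](O[Si](C)(C)C)(C(C)C)[C@H]2[C@]3(O[Si](C)(C)C)C(C(=O)OCC=C)=C(C)[C@@H]3C[C@@]12C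
F3 | step 12 | (1S,3S,3aR,4S,8aR)-1-[(tert-butyldimethylsilyl)oxy]-6,8a-dimethyl-3-(propan-2-yl)-1,2,3,3a,4,5,8,8a-octahydroazulene-3,4-diol (C4 epimer of 21) | CC(C)(C)[Si](C)(C)O[C@H]1C[C@](O)(C(C)C)[C@H]2[C@@H](O)CC(C)=CC[C@@]12C
F4 | step 15 | (1S,3S,3aR,4R,8aR)-1-({2-[bis(2,2,2-trifluoroethoxy)phosphoryl]propanoyl}oxy)-3-hydroxy-6,8a-dimethyl-3-(propan-2-yl)-1,2,3,3a,4,5,8,8a-octahydroazulen-4-yl 3,4,5-trimethoxybenzoate (both epimers at the phosphonate-bearing carbon) | CC(C(=O)O[C@H]1C[C@](O)(C(C)C)[C@H]2[C@H](OC(=O)c3cc(OC)c(OC)c(OC)c3)CC(C)=CC[C@@]12C)P(=O)(OCC(F)(F)F)OCC(F)(F)F
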